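**Strategy.** Atoms carry labdane numbers. Ring B is cut across C5–C6 and C9–C10, which frees ring A as 2,2,6-trimethylcyclohexanone: its carbonyl carbon (C5) and its only enolisable carbon (C10; C4 is quaternary) are exactly the adjacent ring-A atoms that flank ring B. An asymmetric Robinson annulation with 3-methylbut-3-en-2-one (C6–C9 plus the C8 methyl) forms both bonds and the C10 quaternary centre in one flask. The C7 carbonyl left behind then relays configuration to C9 by syn-SN2′ vinylation, the new C7=C8 olefin is oxygenated at C8 from the α face, and the oxocane (O, C8, C9, C11–C15) is closed by etherification with an enantiopure C12–C16 unit and ring-closing metathesis.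

Key step: step 1

Remark: labdane numbering is used in the Why lines (decalin C1–C10, gem-dimethyl on C4, methyls on C8 and C10, side chain C11–C16, ether oxygen between C8 and C15); the sense of induction of the chiral acid (step 1) and of the iridium ligand (step 10) is assumed as drawn, and the mirror-image catalyst is taken if the opposite sense is found.

Step 1
Reactants: 1 2,2,6-trimethylcyclohexan-1-one (racemic); 2 3-methylbut-3-en-2-one
Product: 5 (3S,4aR)-3,4a,8,8-tetramethyl-4,4a,5,6,7,8-hexahydronaphthalen-2(3H)-one, via Michael diketone 3 (not isolated), via aldol ketol 4 (not isolated)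
Conditions: (R)-TRIP (5 mol%), toluene, 50 °C; then NaOMe (0.3 equiv), MeOH, 60 °C, same flask
Reagents that add atoms: none
Why: The phosphoric acid promotes enolisation of 1, possible only toward C10 because C4 is quaternary, and the enol adds through a hydrogen-bonded transition state to the unsubstituted terminus (C9) of 2 to form C9–C10; methoxide then generates the C6 enolate of the methyl ketone, which adds to the non-enolisable C5 carbonyl and loses water to give the conjugated enone (C5–C6). The closest known reaction type is the Brønsted-acid (enol) catalysed asymmetric Michael addition of α-branched cyclic ketones to vinyl ketones followed by aldol condensation, i.e. an asymmetric Robinson annulation. Ring B closes by a 6-(enolendo)-exo-trig aldol addition. The C10 quaternary centre is set by the chiral pocket of the acid, which shields one face of the tetrasubstituted enol, whereas the C8 centre is epimerisable and is erased in step 3. The step needs regioselectivity, secured by the single enolisable position of 1 and the single productive aldol mode of 3, and enantioselectivity, secured by the catalyst.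

Step 2
Reactants: 5 (3S,4aR)-3,4a,8,8-tetramethyl-4,4a,5,6,7,8-hexahydronaphthalen-2(3H)-one
Product: 6 (3S,4aR,8aS)-3,4a,8,8-tetramethyloctahydronaphthalen-2(1H)-one
Conditions: H2 (1 atm), Pd/C, EtOAc, rt
Reagents that add atoms: none
Why: Heterogeneous hydrogenation of the enone should deliver hydrogen to C5 from the α face, away from the C10 methyl and the axial C4 methyl, to give the trans ring fusion (the C8 epimers are both serviceable).

Step 3
Reactants: 6 (3S,4aR,8aS)-3,4a,8,8-tetramethyloctahydronaphthalen-2(1H)-one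
Product: 7 (4aR,8aS)-3,4a,8,8-tetramethyl-4a,5,6,7,8,8a-hexahydronaphthalen-2(1H)-one
Conditions: IBX, DMSO, 70 °C
Reagents that add atoms: none
Why: IBX dehydrogenation of ketones proceeds through the enol, and the more substituted C7–C8 enol should place the new double bond at C8=C9, while the C5–H side is screened by the C4 gem-dimethyl group.

Step 4
Reactants: 7 (4aR,8aS)-3,4a,8,8-tetramethyl-4a,5,6,7,8,8a-hexahydronaphthalen-2(1H)-one
Product: 8 (2S,4aR,8aS)-3,4a,8,8-tetramethyl-1,2,4a,5,6,7,8,8a-octahydronaphthalen-2-ol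
Conditions: NaBH4, CeCl3·7H2O, MeOH, −40 °C
Reagents that add atoms: none
Why: Luche 1,2-reduction, in which hydride should attack C7 axially from the α face, as in related fused cyclohexenones, to give the pseudo-equatorial 7β alcohol.

Step 5
Reactants: 8 (2S,4aR,8aS)-3,4a,8,8-tetramethyl-1,2,4a,5,6,7,8,8a-octahydronaphthalen-2-ol
Product: 9 (2S,4aR,8aS)-3,4a,8,8-tetramethyl-1,2,4a,5,6,7,8,8a-octahydronaphthalen-2-yl N-phenylcarbamate
Conditions: PhNCO, Et3N (cat.), CH2Cl2, rt
Reagents that add atoms: phenyl isocyanate, O=C=Nc1ccccc1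
Why: Addition of the allylic alcohol to the isocyanate gives the carbamate without touching the C7 stereocentre.

Step 6
Reactants: 9 (2S,4aR,8aS)-3,4a,8,8-tetramethyl-1,2,4a,5,6,7,8,8a-octahydronaphthalen-2-yl N-phenylcarbamate
Product: 10 (1S,4aS,8aS)-1-ethenyl-2,5,5,8a-tetramethyl-1,4,4a,5,6,7,8,8a-octahydronaphthalene
Conditions: MeLi (1 equiv), THF, −78 °C; CuI (1 equiv); CH2=CHMgBr (1 equiv), −78 °C → rt
Reagents that add atoms: vinylmagnesium bromide, C=C[Mg]Br
Why: Syn-SN2′ substitution of the N-metallated allylic carbamate, in which nitrogen-bound copper delivers the vinyl group to C9 on the β face occupied by the C7 carbamate, should set C9 by 1,3-chirality transfer and move the double bond to C7=C8.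

Step 7
Reactants: 10 (1S,4aS,8aS)-1-ethenyl-2,5,5,8a-tetramethyl-1,4,4a,5,6,7,8,8a-octahydronaphthalene
Product: 11 (1R,2S,3R,4aS,8aS)-1-ethenyl-2,3-epoxy-2,5,5,8a-tetramethyldecahydronaphthalene
Conditions: mCPBA, NaHCO3, CH2Cl2, 0 °C
Reagents that add atoms: 3-chloroperoxybenzoic acid (mCPBA), OOC(=O)c1cccc(Cl)c1
Why: The peracid should epoxidise the electron-rich trisubstituted C7=C8 bond in preference to the monosubstituted vinyl group, and from the α face because the β face is screened by the C10 methyl and the C9 vinyl group.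

Step 8
Reactants: 11 (1R,2S,3R,4aS,8aS)-1-ethenyl-2,3-epoxy-2,5,5,8a-tetramethyldecahydronaphthalene
Product: 12 (1R,2R,4aS,8aS)-1-ethenyl-2,5,5,8a-tetramethyldecahydronaphthalen-2-ol
Conditions: LiEt3BH, THF, 0 → 60 °C
Reagents that add atoms: none
Why: Hydride opens the trisubstituted epoxide by SN2 attack at the less substituted C7, which leaves the 8α tertiary alcohol with its C8–O bond untouched.

Step 9
Reactants: 13 (E)-4-(benzyloxy)but-2-en-1-ol
Product: 14 (E)-4-(benzyloxy)but-2-en-1-yl methyl carbonate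
Conditions: ClCO2Me, pyridine, CH2Cl2, 0 °C
Reagents that add atoms: methyl chloroformate, COC(=O)Cl
Why: Simple O-acylation of the primary allylic alcohol installs the leaving group for allylic substitution.

Step 10
Reactants: 14 (E)-4-(benzyloxy)but-2-en-1-yl methyl carbonate; 15 dimethyl malonate
Product: 16 dimethyl 2-[(2R)-1-(benzyloxy)but-3-en-2-yl]propanedioate
Conditions: [Ir(cod)Cl]2 (2 mol%), (S,S,S)-binaphthol-derived bis(1-phenylethyl)phosphoramidite (4 mol%), TBD (8 mol%), THF, rt
Reagents that add atoms: none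
Why: Iridium-catalysed asymmetric allylic alkylation, in which the malonate attacks the substituted terminus of the allyl–iridium complex, should give the branched product with the future C13 configuration set by the chiral phosphoramidite.

Step 11
Reactants: 16 dimethyl 2-[(2R)-1-(benzyloxy)but-3-en-2-yl]propanedioate
Product: 17 methyl (3S)-3-[(benzyloxy)methyl]pent-4-enoate
Conditions: NaCl, H2O, DMSO, 150 °C
Reagents that add atoms: none
Why: Krapcho dealkoxycarbonylation removes one ester group while the non-acidic allylic stereocentre is retained.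

Step 12
Reactants: 17 methyl (3S)-3-[(benzyloxy)methyl]pent-4-enoate
Product: 18 (3S)-3-[(benzyloxy)methyl]pent-4-en-1-ol
Conditions: LiAlH4, Et2O, 0 °C
Reagents that add atoms: none
Why: Hydride reduction of the ester gives the primary alcohol that becomes C15.

Step 13
Reactants: 18 (3S)-3-[(benzyloxy)methyl]pent-4-en-1-ol
Product: 19 (3S)-3-[(benzyloxy)methyl]pent-4-en-1-yl 4-methylbenzenesulfonate
Conditions: TsCl, Et3N, DMAP (cat.), CH2Cl2, 0 °C
Reagents that add atoms: 4-methylbenzenesulfonyl chloride, Cc1ccc(cc1)S(=O)(=O)Cl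
Why: Sulfonylation of the unhindered primary alcohol gives a tosylate that is stable towards the neighbouring benzyl ether.

Step 14
Reactants: 12 (1R,2R,4aS,8aS)-1-ethenyl-2,5,5,8a-tetramethyldecahydronaphthalen-2-ol; 19 (3S)-3-[(benzyloxy)methyl]pent-4-en-1-yl 4-methylbenzenesulfonate
Product: 20 (1R,2R,4aS,8aS)-2-{[(3S)-3-[(benzyloxy)methyl]pent-4-en-1-yl]oxy}-1-ethenyl-2,5,5,8a-tetramethyldecahydronaphthalene
Conditions: KH, 18-crown-6, THF, 0 °C; then 19, rt → 45 °C
Reagents that add atoms: none
Why: Williamson etherification, in which the potassium alkoxide of 12 displaces the primary tosylate (a leaving group that favours substitution over elimination with tertiary alkoxides), and C8 keeps its configuration because only the O–H bond is broken.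

Step 15
Reactants: 20 (1R,2R,4aS,8aS)-2-{[(3S)-3-[(benzyloxy)methyl]pent-4-en-1-yl]oxy}-1-ethenyl-2,5,5,8a-tetramethyldecahydronaphthalene
Product: 21 (5S,8R,9R,10S,13S)-16-(benzyloxy)-8,15-epoxylabd-11-ene with Z ring olefin
Conditions: second-generation Grubbs catalyst (5 mol%), CH2Cl2 (2 mM), 40 °C
Reagents that add atoms: none
Why: Ring-closing metathesis of the two vinyl groups, held close by the trans-diequatorial C8–O and C9–C11 bonds of the rigid decalin, should close the eight-membered ether as the Z olefin with loss of ethene.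

Step 16
Reactants: 21 (5S,8R,9R,10S,13S)-16-(benzyloxy)-8,15-epoxylabd-11-ene with Z ring olefin
Product: 22 (5S,8R,9R,10S,13R)-8,15-epoxylabdan-16-ol
Conditions: H2 (1 atm), Pd/C, EtOH, rt
Reagents that add atoms: none
Why: Hydrogenation saturates C11=C12 and hydrogenolysis removes the benzyl group, with no stereocentre formed or touched.

Step 17
Reactants: 22 (5S,8R,9R,10S,13R)-8,15-epoxylabdan-16-ol
Product: 23 (5S,8R,9R,10S,13R)-8,15-epoxylabdan-16-yl acetate
Conditions: Ac2O, pyridine, DMAP (cat.), CH2Cl2, rt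
Reagents that add atoms: acetic anhydride, CC(=O)OC(C)=O
Why: Acetylation of the primary alcohol gives the target.

**Compound list**

1 | 2,2,6-trimethylcyclohexan-1-one (racemic) | CC1CCCC(C)(C)C1=O | starting material
2 | 3-methylbut-3-en-2-one | CC(=O)C(C)=C | starting material
3 | (6R)-2,2,6-trimethyl-6-(2-methyl-3-oxobutyl)cyclohexan-1-one (side-chain epimers, not isolated) | CC(=O)C(C)C[C@@]1(C)CCCC(C)(C)C1=O | intermediate
4 | (4aR)-8a-hydroxy-3,4a,8,8-tetramethyloctahydronaphthalen-2(1H)-one (epimers at C3 and C8a, not isolated) | CC1C[C@@]2(C)CCCC(C)(C)C2(O)CC1=O | intermediate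
5 | (3S,4aR)-3,4a,8,8-tetramethyl-4,4a,5,6,7,8-hexahydronaphthalen-2(3H)-one | C[C@@H]1C(=O)C=C2C(C)(C)CCC[C@]2(C)C1 | intermediate
6 | (3S,4aR,8aS)-3,4a,8,8-tetramethyloctahydronaphthalen-2(1H)-one | C[C@@H]1C(=O)C[C@H]2C(C)(C)CCC[C@]2(C)C1 | intermediate
7 | (4aR,8aS)-3,4a,8,8-tetramethyl-4a,5,6,7,8,8a-hexahydronaphthalen-2(1H)-one | CC1=C[C@@]2(C)CCCC(C)(C)[C@@H]2CC1=O | intermediate
8 | (2S,4aR,8aS)-3,4a,8,8-tetramethyl-1,2,4a,5,6,7,8,8a-octahydronaphthalen-2-ol | CC1=C[C@@]2(C)CCCC(C)(C)[C@@H]2C[C@@H]1O | intermediate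
9 | (2S,4aR,8aS)-3,4a,8,8-tetramethyl-1,2,4a,5,6,7,8,8a-octahydronaphthalen-2-yl N-phenylcarbamate | CC1=C[C@@]2(C)CCCC(C)(C)[C@@H]2C[C@@H]1OC(=O)Nc1ccccc1 | intermediate
10 | (1S,4aS,8aS)-1-ethenyl-2,5,5,8a-tetramethyl-1,4,4a,5,6,7,8,8a-octahydronaphthalene | CC1=CC[C@H]2C(C)(C)CCC[C@]2(C)[C@H]1C=C | intermediate
11 | (1R,2S,3R,4aS,8aS)-1-ethenyl-2,3-epoxy-2,5,5,8a-tetramethyldecahydronaphthalene | O3[C@]1(C)[C@H]3C[C@H]2C(C)(C)CCC[C@]2(C)[C@H]1C=C | intermediate
12 | (1R,2R,4aS,8aS)-1-ethenyl-2,5,5,8a-tetramethyldecahydronaphthalen-2-ol | O[C@]1(C)CC[C@H]2C(C)(C)CCC[C@]2(C)[C@H]1C=C | intermediate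
13 | (E)-4-(benzyloxy)but-2-en-1-ol | OC/C=C/COCc1ccccc1 | starting material
14 | (E)-4-(benzyloxy)but-2-en-1-yl methyl carbonate | COC(=O)OC/C=C/COCc1ccccc1 | intermediate
15 | dimethyl malonate | COC(=O)CC(=O)OC | starting material
16 | dimethyl 2-[(2R)-1-(benzyloxy)but-3-en-2-yl]propanedioate | C=C[C@@H](COCc1ccccc1)C(C(=O)OC)C(=O)OC | intermediate
17 | methyl (3S)-3-[(benzyloxy)methyl]pent-4-enoate | C=C[C@@H](COCc1ccccc1)CC(=O)OC | intermediate
18 | (3S)-3-[(benzyloxy)methyl]pent-4-en-1-ol | C=C[C@@H](COCc1ccccc1)CCO | intermediate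
19 | (3S)-3-[(benzyloxy)methyl]pent-4-en-1-yl 4-methylbenzenesulfonate | C=C[C@@H](COCc1ccccc1)CCOS(=O)(=O)c1ccc(C)cc1 | intermediate
20 | (1R,2R,4aS,8aS)-2-{[(3S)-3-[(benzyloxy)methyl]pent-4-en-1-yl]oxy}-1-ethenyl-2,5,5,8a-tetramethyldecahydronaphthalene | C=C[C@@H](COCc1ccccc1)CCO[C@]1(C)CC[C@H]2C(C)(C)CCC[C@]2(C)[C@H]1C=C | intermediate
21 | (5S,8R,9R,10S,13S)-16-(benzyloxy)-8,15-epoxylabd-11-ene with Z ring olefin | O(Cc1ccccc1)C[C@H]2CCO[C@]3(C)CC[C@H]4C(C)(C)CCC[C@]4(C)[C@H]3/C=C\2 | intermediate
22 | (5S,8R,9R,10S,13R)-8,15-epoxylabdan-16-ol | OC[C@H]1CCO[C@]2(C)CC[C@H]3C(C)(C)CCC[C@]3(C)[C@H]2CC1 | intermediate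
23 | (5S,8R,9R,10S,13R)-8,15-epoxylabdan-16-yl acetate | CC(=O)OC[C@H]1CCO[C@]2(C)CC[C@H]3C(C)(C)CCC[C@]3(C)[C@H]2CC1 | target

**Step count.** Total: 17 steps. Longest linear sequence: 12 steps (steps 1–8 and 14–17).

**Steps most likely to fail**

Step 1. The hindered ketone may enolise too slowly, the enone may polymerise, or the acid may discriminate the faces of C10 poorly. The fallback sets out from 1 and moves chirality control to a stoichiometric auxiliary. Condensation of 1 with (S)-1-phenylethylamine (TiCl4, Et3N, toluene) should give the imine F1. Its secondary enamine tautomer should add to 2 (THF, 40 °C) in an aza-ene-type Michael addition under control of the auxiliary to give the keto imine F2. Hydrolysis with aqueous AcOH should release diketone 3, where the route is rejoined; 3 is closed to 5 with NaOMe as in the second stage of step 1.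

Step 6. Copper may fail to transfer the vinyl group to the hindered C9 next to the quaternary C10, or the syn-selectivity may be lost through direct substitution at C7. The fallback sets out from 8 and replaces the substitution by a sigmatropic shift. O-alkylation with Bu3SnCH2I (KH, THF) should give the stannylmethyl ether F3. Tin–lithium exchange (n-BuLi, THF, −78 °C) should trigger a Still–Wittig [2,3]-rearrangement that places CH2OH on the β face of C9 and gives drimenol F4. Dess–Martin oxidation should give drimenal F5, and methylenation with Ph3P=CH2 should return to 10.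

Step 14. The hindered, strongly basic tertiary alkoxide may eliminate the tosylate or attack at sulfur instead of forming the C–O bond. The fallback sets out from 12 and 17 and makes the C8–O bond by acylation. Saponification of 17 (LiOH, THF/H2O) should give (3S)-3-[(benzyloxy)methyl]pent-4-enoic acid F6, which oxalyl chloride converts into the acid chloride F7. Acylation of the lithium alkoxide of 12 (n-BuLi, THF, −78 °C) should give the ester F8. Ring-closing metathesis (second-generation Grubbs catalyst, CH2Cl2, 40 °C) should give the eight-membered unsaturated lactone F9. Reduction with i-Bu2AlH (−78 °C) to the lactol F10, followed by Et3SiH and BF3·OEt2, should give the cyclic ether 21, where the route is rejoined.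

**Further compounds**

F1 | step 1 | (S)-1-phenyl-N-(2,2,6-trimethylcyclohexylidene)ethanamine | C[C@H](N=C1C(C)CCCC1(C)C)c1ccccc1
F2 | step 1 | (S)-1-phenyl-N-[(6R)-2,2,6-trimethyl-6-(2-methyl-3-oxobutyl)cyclohexylidene]ethanamine | CC(=O)C(C)C[C@@]1(C)CCCC(C)(C)C1=N[C@@H](C)c1ccccc1
F3 | step 6 | tributyl({[(2S,4aR,8aS)-3,4a,8,8-tetramethyl-1,2,4a,5,6,7,8,8a-octahydronaphthalen-2-yl]oxy}methyl)stannane | CC1=C[C@@]2(C)CCCC(C)(C)[C@@H]2C[C@@H]1OC[Sn](CCCC)(CCCC)CCCC
F4 | step 6 | drimenol, [(1S,4aS,8aS)-2,5,5,8a-tetramethyl-1,4,4a,5,6,7,8,8a-octahydronaphthalen-1-yl]methanol | CC1=CC[C@H]2C(C)(C)CCC[C@]2(C)[C@H]1CO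
F5 | step 6 | drimenal, (1S,4aS,8aS)-2,5,5,8a-tetramethyl-1,4,4a,5,6,7,8,8a-octahydronaphthalene-1-carbaldehyde | CC1=CC[C@H]2C(C)(C)CCC[C@]2(C)[C@H]1C=O
F6 | step 14 | (3S)-3-[(benzyloxy)methyl]pent-4-enoic acid | C=C[C@@H](COCc1ccccc1)CC(=O)O
F7 | step 14 | (3S)-3-[(benzyloxy)methyl]pent-4-enoyl chloride | C=C[C@@H](COCc1ccccc1)CC(=O)Cl
F8 | step 14 | (1R,2R,4aS,8aS)-1-ethenyl-2,5,5,8a-tetramethyldecahydronaphthalen-2-yl (3S)-3-[(benzyloxy)methyl]pent-4-enoate | C=C[C@@H](COCc1ccccc1)CC(=O)O[C@]1(C)CC[C@H]2C(C)(C)CCC[C@]2(C)[C@H]1C=C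
F9 | step 14 | (5S,8R,9R,10S,13S)-16-(benzyloxy)-8,15-epoxylabd-11-en-15-one with Z ring olefin | O(Cc1ccccc1)C[C@H]2CC(=O)O[C@]3(C)CC[C@H]4C(C)(C)CCC[C@]4(C)[C@H]3/C=C\2
F10 | step 14 | (5S,8R,9R,10S,13S)-16-(benzyloxy)-8,15-epoxylabd-11-en-15-ol with Z ring olefin (lactol, C15 epimers) | O(Cc1ccccc1)C[C@H]2CC(O)O[C@]3(C)CC[C@H]4C(C)(C)CCC[C@]4(C)[C@H]3/C=C\2
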